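Substrate goes slowly enough in the elm flask, with 0.88 mM of free catalyst, that 53.3% of it still stands after 12.0 min, while 7.4% stands as target.

the same everywhere: free catalyst 0.88 mM
- elm: substrate 0.40 M; reagent 0.40 M; run made earlier
- larch: substrate 0.56 M; reagent 0.40 M; run made earlier
- birch: substrate 0.88 M; reagent 0.40 M; run made earlier
- ash: substrate 0.40 M; reagent 0.20 M; run made earlier
- dusk: substrate 0.40 M; reagent 0.400 M; a closed flask charged with all of it at once and left for 12 min; time 12 min
- autumn: substrate 0.40 M; reagent 0.400 M; one stirred flow tank at steady state, fed with the mixture as stated, mean residence time 12 min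
- midnight: substrate 0.40 M (fed, over 9.60 min); reagent 0.400 M; all but substrate at the start; substrate goes in evenly over 9.60 min, the run ends at 12 min; time 12 min
- winter: substrate 0.40 M; reagent 0.400 M (fed, over 9.60 min); a stirred flask in which reagent is dosed at a steady rate over 9.60 min without added volume, worked up at 12 min; time 12 min

| run | time / min | target / % | substrate / % |
|---|---|---|---|
| elm | 3.00 | 3.9 | 88.5 |
| elm | 6.00 | 5.2 | 76.6 |
| elm | 10.0 | 5.7 | 60.8 |
| elm | 12.0 | 7.4 | 53.3 |
| larch | 1.00 | 1.8 | 98.0 |
| larch | 2.50 | 2.3 | 93.5 |
| larch | 6.00 | 3.5 | 80.3 |
| larch | 15.0 | 4.7 | 52.7 |
| birch | 4.00 | 1.0 | 91.8 |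
| birch | 8.00 | 1.2 | 80.9 |
| birch | 10.0 | 0.9 | 75.9 |
| birch | 15.0 | 0.9 | 63.6 |
| ash | 4.00 | 3.6 | 85.0 |
| ash | 8.00 | 4.6 | 69.1 |
| ash | 10.0 | 5.5 | 62.0 |
| ash | 15.0 | 6.2 | 44.0 |

(readings scatter by 0.5 percentage points)

- percentages count the substrate that a species holds: one side product counts as two
- target is meant together with its idle complex
- the stated concentrations are those of everything mixed, before any reaction; amounts are the same in each set-up
- what may be going on: free catalyst + target <-> idle complex; catalyst intermediate A -> catalyst intermediate B; reagent + catalyst intermediate B -> catalyst intermediate C; catalyst intermediate C <-> free catalyst + target; target <-> isomer of the product; substrate + target -> side product; substrate + free catalyst -> catalyst intermediate A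
- the feed brings no volume worth counting
- the earlier runs were made in a closed, stirred flask

- the set-up with the highest amount of target at the outlet or at the end, in percent of the substrate put in ("none" if the first two lie within 2 percentage points) (dusk / autumn / midnight / winter / none)
- amount of target at the outlet or at the end, in percent of the substrate put in, dusk
- amount of target at the outlet or at the end, in percent of the substrate put in, autumn
- amount of target at the outlet or at the end, in percent of the substrate put in, midnight
- amount of target at the outlet or at the end, in percent of the substrate put in, winter

I keep the books on substrate. Let L be the share lost, P the share standing as target or its isomer, and E the share of target eaten by substrate. Each side product holds two, one eaten target and one substrate, so the entries close as L = P + 2E.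

In the larch flask at 15.0 min, L is 47.3%; the isomer is not among the readings, so I enter the target reading 4.7% for P, which understates P by an unread amount and leaves E at 21.3%, too high by half that amount. If target stands near its balance, its loss is pseudo-first-order, with lifetime 1/(kS) for S the substrate concentration, and the ratio N = E/P counts the lifetimes passed, here 4.53. Dividing N by S and by the time gives the eating constant k, the rate constant with which substrate consumes target, 1.02 M⁻¹ min⁻¹, a reading that carries the scatter of its two values. Putting E = NP into the books gives P = L/(1 + 2N).

Dusk repeats the elm recipe, so I take the elm substrate reading at 12.0 min. That gives N = 2.62 and a lifetime of 4.58 min, shorter than the run, so I commit to P = 7.49% for dusk, target and isomer together, with the target asked for standing below that by the unread isomer.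

The forecast says “target is mainly consumed by substrate”. It gives dusk 7.1% (6.4% to 7.8%), autumn 6% (4.8% to 7.2%), midnight 7.6% (5.8% to 9.8%), winter 7% (6% to 7.8%), and best: none. My dusk figure, which counts the isomer with target, lies above its 7.1% for target, inside its range.

The flasks give dusk 6.63%, autumn 5.53%, midnight 6.29%, winter 6.48%, and best: none.

    free catalyst + target ⇌ idle complex, settled at all times (K = 1.90 M⁻¹)
    catalyst intermediate A → catalyst intermediate B (k = 0.824 s⁻¹)
    reagent + catalyst intermediate B → catalyst intermediate C (k = 24.6 M⁻¹ s⁻¹)
    catalyst intermediate C ⇌ free catalyst + target (K = 0.230 M, k = 0.382 s⁻¹)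
    target ⇌ isomer of the product (K = 1.90, k = 3.20 × 10⁻⁴ s⁻¹)
    substrate + target → side product (k = 0.0192 M⁻¹ s⁻¹)
    substrate + free catalyst → catalyst intermediate A (k = 1.95 M⁻¹ s⁻¹)

In dusk, target and isomer together stand at 7.68% against my 7.49%. A neighbouring flask, dusk with 0.10 M of substrate, keeps 36% of it unreacted at 12.0 min. The same k then gives N = 0.438, fewer lifetimes than in dusk, and P = 34.1%. That flask holds 29.5% as target and 4.23% as isomer, together 33.7%.

Readings and results are simulated from invented constants.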